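Everything rests on cutting ring A, the ketone-bearing dihydroxychroman, at C3–C4, the bond in the two-carbon bridge that joins the quaternary ether carbon C2 to aryl carbon C4a. Ring-closing olefin metathesis forms this bond as the C3=C4 alkene of a 2H-chromene and closes the pyran in one operation; hydrogenation then gives the chroman. The metathesis substrate is the open ring B dihydrochalcone carrying a 2-methylbut-3-en-2-yl ether on the phloroglucinol oxygen para to the ketone and a vinyl group on the adjacent ring carbon, so that O1–C2 and C4–C4a are already in place and only the 6-acyl-5,7-dihydroxy chromene can form.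

Key step: step 7

Remark on the chemistry: the target has no stereocentre; the vinyl group is installed before the tertiary ether because an arylpalladium intermediate ortho to a propargyl or allyl ether would cyclise by 5-exo carbopalladation (or ionise the allyl ether) instead of cross-coupling.

Step 1
Reactants: 1 3-(4-hydroxyphenyl)propanoic acid; 2 2-methylbut-3-en-2-ol
Product: 4 3-(2,2-dimethylchroman-6-yl)propanoic acid, via ortho-prenyl phenol 3 (not isolated)
Conditions: 2 (1.3 equiv, slow addition), MeSO3H (cat.), 1,2-dichloroethane/1,4-dioxane, 70 °C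
Reagents that add atoms: none
Why: Acid-catalysed Friedel–Crafts prenylation by the prenyl cation ortho to the phenol (para is blocked) gives 3, and Markovnikov hydroalkoxylation of its alkene by the neighbouring phenol should close the 2,2-dimethylchroman while the carboxylic acid is a spectator.

Step 2
Reactants: 4 3-(2,2-dimethylchroman-6-yl)propanoic acid; 5 phloroglucinol
Product: 6 3-(2,2-dimethylchroman-6-yl)-1-(2,4,6-trihydroxyphenyl)propan-1-one
Conditions: BF3·OEt2 (neat, as solvent), 80 °C; then aq NaOAc
Reagents that add atoms: none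
Why: Friedel–Crafts C-acylation of the threefold-symmetric, highly nucleophilic phloroglucinol by the BF3-activated acid should stop after one acylation because the chelated aryl ketone is deactivated, and the chroman is the thermodynamically favoured form of ring B under Lewis acid.

Step 3
Reactants: 6 3-(2,2-dimethylchroman-6-yl)-1-(2,4,6-trihydroxyphenyl)propan-1-one
Product: 7 3-(2,2-dimethylchroman-6-yl)-1-(2,4,6-trihydroxy-3-iodophenyl)propan-1-one
Conditions: NIS (1.0 equiv), MeCN/THF, −20 → 0 °C, dark
Reagents that add atoms: N-iodosuccinimide, O=C1CCC(=O)N1I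
Why: Electrophilic aromatic iodination at one of the two equivalent, doubly oxygen-activated ring A carbons, where one equivalent of reagent at low temperature should favour mono-iodination and the singly alkoxylated ring B is inert without added acid.

Step 4
Reactants: 7 3-(2,2-dimethylchroman-6-yl)-1-(2,4,6-trihydroxy-3-iodophenyl)propan-1-one
Product: 8 3-(2,2-dimethylchroman-6-yl)-1-(2,4,6-trihydroxy-3-vinylphenyl)propan-1-one
Conditions: vinylboronic acid pinacol ester (1.5 equiv), Pd(OAc)2 (5 mol%), SPhos (10 mol%), K2CO3 (3 equiv), 1,4-dioxane/H2O (4:1), 70 °C, argon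
Reagents that add atoms: 4,4,5,5-tetramethyl-2-vinyl-1,3,2-dioxaborolane, C=CB1OC(C)(C)C(C)(C)O1
Why: Suzuki–Miyaura vinylation of the aryl iodide, in which the electron-rich biaryl phosphine should drive oxidative addition into the hindered, oxygen-rich iodide and no unsaturated ortho ether is yet present to intercept the arylpalladium intermediate.

Step 5
Reactants: 8 3-(2,2-dimethylchroman-6-yl)-1-(2,4,6-trihydroxy-3-vinylphenyl)propan-1-one; 9 3-chloro-3-methylbut-1-yne
Product: 10 1-[2,6-dihydroxy-4-(2-methylbut-3-yn-2-yloxy)-3-vinylphenyl]-3-(2,2-dimethylchroman-6-yl)propan-1-one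
Conditions: 9 (1.3 equiv), K2CO3 (1.5 equiv), KI (0.2 equiv), CuI (5 mol%), acetone, 45 °C, argon
Reagents that add atoms: none
Why: Copper-assisted O-alkylation of a phenoxide by a tertiary propargylic chloride, selective for the oxygen para to the ketone because it is the most acidic hydroxyl and is not tied to the carbonyl by hydrogen bonding, at a temperature well below the onset of propargyl Claisen rearrangement.

Step 6
Reactants: 10 1-[2,6-dihydroxy-4-(2-methylbut-3-yn-2-yloxy)-3-vinylphenyl]-3-(2,2-dimethylchroman-6-yl)propan-1-one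
Product: 11 1-[2,6-dihydroxy-4-(2-methylbut-3-en-2-yloxy)-3-vinylphenyl]-3-(2,2-dimethylchroman-6-yl)propan-1-one
Conditions: H2 (1 atm, stopped after 1 equiv), Pd/CaCO3 poisoned with Pb(OAc)2 (Lindlar catalyst), quinoline, EtOAc, 20 °C
Reagents that add atoms: none
Why: Lindlar semihydrogenation, in which the terminal alkyne binds the poisoned palladium surface far more strongly than the hindered styrene or the product alkene, so reduction should stop at the 1,1-dimethylallyl ether with the ketone and aryl C–O bonds untouched.

Step 7
Reactants: 11 1-[2,6-dihydroxy-4-(2-methylbut-3-en-2-yloxy)-3-vinylphenyl]-3-(2,2-dimethylchroman-6-yl)propan-1-one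
Product: 12 1-(5,7-dihydroxy-2,2-dimethyl-2H-chromen-6-yl)-3-(2,2-dimethylchroman-6-yl)propan-1-one
Conditions: second-generation Grubbs catalyst (H2IMes)(PCy3)Cl2Ru=CHPh (5 mol%), CH2Cl2 (degassed, acid-free, 5 mM), 25 °C
Reagents that add atoms: none
Why: The ruthenium benzylidene exchanges onto one terminal alkene, adds intramolecularly to the other by [2+2] cycloaddition to a ruthenacyclobutane and cycloreverts, releasing the chromene and a ruthenium methylidene that carries the chain and expels ethylene. The closest known reaction type is ring-closing metathesis of 2-vinylaryl allyl ethers to 2H-chromenes, including 2,2-dimethyl cases. The six-membered pyran of ring A is closed by forming the endocyclic C3=C4 double bond from the two former terminal alkene carbons, with O1–C2 and C4–C4a already present. No stereocentre is formed and the ring alkene can only be cis. The step needs metathesis to win over [3,3] shift or ionisation of the tertiary allyl aryl ether and over oligomerisation, which room temperature, high dilution, acid-free solvent and the gem-dimethyl (Thorpe–Ingold) bias at C2 should secure. The regiochemistry needs no control in this step, since the ether oxygen para to the ketone and the vinyl group on the adjacent carbon allow only this chromene.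

Step 8
Reactants: 12 1-(5,7-dihydroxy-2,2-dimethyl-2H-chromen-6-yl)-3-(2,2-dimethylchroman-6-yl)propan-1-one
Product: 13 1-(5,7-dihydroxy-2,2-dimethylchroman-6-yl)-3-(2,2-dimethylchroman-6-yl)propan-1-one
Conditions: H2 (1 atm), Pd/C (10 wt%), EtOAc, 20 °C
Reagents that add atoms: none
Why: Heterogeneous catalytic hydrogenation of the cis-disubstituted styrenyl C3=C4 alkene, under which the doubly chelated aryl ketone and both chroman ethers should remain intact and no stereocentre arises.

Compound list
1 | 3-(4-hydroxyphenyl)propanoic acid | O=C(O)CCc1ccc(O)cc1 | starting material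
2 | 2-methylbut-3-en-2-ol | CC(C)(O)C=C | starting material
3 | 3-[4-hydroxy-3-(3-methylbut-2-en-1-yl)phenyl]propanoic acid | CC(C)=CCc1cc(CCC(=O)O)ccc1O | intermediate
4 | 3-(2,2-dimethylchroman-6-yl)propanoic acid | CC1(C)CCc2cc(CCC(=O)O)ccc2O1 | intermediate
5 | phloroglucinol | Oc1cc(O)cc(O)c1 | starting material
6 | 3-(2,2-dimethylchroman-6-yl)-1-(2,4,6-trihydroxyphenyl)propan-1-one | CC1(C)CCc2cc(CCC(=O)c3c(O)cc(O)cc3O)ccc2O1 | intermediate
7 | 3-(2,2-dimethylchroman-6-yl)-1-(2,4,6-trihydroxy-3-iodophenyl)propan-1-one | CC1(C)CCc2cc(CCC(=O)c3c(O)cc(O)c(I)c3O)ccc2O1 | intermediate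
8 | 3-(2,2-dimethylchroman-6-yl)-1-(2,4,6-trihydroxy-3-vinylphenyl)propan-1-one | CC1(C)CCc2cc(CCC(=O)c3c(O)cc(O)c(C=C)c3O)ccc2O1 | intermediate
9 | 3-chloro-3-methylbut-1-yne | C#CC(C)(C)Cl | starting material
10 | 1-[2,6-dihydroxy-4-(2-methylbut-3-yn-2-yloxy)-3-vinylphenyl]-3-(2,2-dimethylchroman-6-yl)propan-1-one | C#CC(C)(C)Oc1cc(O)c(C(=O)CCc2ccc3c(c2)CCC(C)(C)O3)c(O)c1C=C | intermediate
11 | 1-[2,6-dihydroxy-4-(2-methylbut-3-en-2-yloxy)-3-vinylphenyl]-3-(2,2-dimethylchroman-6-yl)propan-1-one | C=CC(C)(C)Oc1cc(O)c(C(=O)CCc2ccc3c(c2)CCC(C)(C)O3)c(O)c1C=C | intermediate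
12 | 1-(5,7-dihydroxy-2,2-dimethyl-2H-chromen-6-yl)-3-(2,2-dimethylchroman-6-yl)propan-1-one | CC1(C)C=Cc2c(O)c(C(=O)CCc3ccc4c(c3)CCC(C)(C)O4)c(O)cc2O1 | intermediate
13 | 1-(5,7-dihydroxy-2,2-dimethylchroman-6-yl)-3-(2,2-dimethylchroman-6-yl)propan-1-one | CC1(C)CCc2cc(CCC(=O)c3c(O)cc4c(c3O)CCC(C)(C)O4)ccc2O1 | target

Total step count: 8. Longest linear sequence: 8 steps (1 to 13).

Steps most likely to fail

Step 7. Sigmatropic [3,3] shift or acid-triggered ionisation of the tertiary allyl aryl ether may compete with ring closure, and the catalyst may stall as a chelated ortho-alkoxybenzylidene or phenol-bound resting state. The fallback sets out from 6 and replaces metathesis by a pericyclic cascade.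
- Triol 6 is O-alkylated at the para oxygen with 9 (K2CO3, KI, CuI, acetone, 45 °C) to give 1-[2,6-dihydroxy-4-(2-methylbut-3-yn-2-yloxy)phenyl]-3-(2,2-dimethylchroman-6-yl)propan-1-one F1.
- Heating F1 in N,N-diethylaniline at 130–150 °C should trigger aromatic propargyl Claisen rearrangement to 3-(2,2-dimethylchroman-6-yl)-1-[2,4,6-trihydroxy-3-(3-methylbuta-1,2-dien-1-yl)phenyl]propan-1-one F2, which is not isolated.
- A [1,5]-hydrogen shift and oxa-6π electrocyclisation of F2 then lead back to the route at 12.
- The two ortho carbons of F1 are equivalent, and closure should use the former ether oxygen because the flanking hydroxyl is held by the ketone.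

Step 5. Site selectivity may be lost (alkylation at the hydrogen-bonded oxygens or twice), and dehydrochlorination of the tertiary chloride may outrun etherification at the vinyl-flanked oxygen. The fallback sets out from 8 and 2 and uses π-allyl palladium chemistry instead of the alkyne.
- Alcohol 2 is converted with n-BuLi and methyl chloroformate (THF, −78 → 0 °C) into methyl 2-methylbut-3-en-2-yl carbonate F3.
- F3 and 8 with Pd(PPh3)4 (2 mol%) in THF at 0 °C should undergo decarboxylative Tsuji–Trost O-allylation.
- The released methoxide deprotonates only the most acidic hydroxyl, and that phenoxide attacks the more substituted terminus of the 1,1-dimethylallyl palladium cation.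
- This comes back to the route at 11, bypassing 10 and the semihydrogenation.

Step 4. Protodeiodination and sluggish oxidative addition of the doubly ortho-oxygenated, phenoxide-rich iodide under aqueous base may occur, together with air oxidation of the polyphenol. The fallback sets out from 7 and masks the phenols before a base-free coupling.
- Exhaustive acetylation (Ac2O, pyridine, DMAP, CH2Cl2, 0–20 °C) gives 2-[3-(2,2-dimethylchroman-6-yl)propanoyl]-4-iodobenzene-1,3,5-triyl triacetate F4.
- Stille coupling with tributyl(vinyl)stannane (Pd(PPh3)4, CuI, DMF, 70 °C) gives 2-[3-(2,2-dimethylchroman-6-yl)propanoyl]-4-vinylbenzene-1,3,5-triyl triacetate F5.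
- Methanolysis (K2CO3, MeOH, 0 °C) removes the three acetates and returns to the route at 8.

Further compounds
F1 | step 7 | 1-[2,6-dihydroxy-4-(2-methylbut-3-yn-2-yloxy)phenyl]-3-(2,2-dimethylchroman-6-yl)propan-1-one | C#CC(C)(C)Oc1cc(O)c(C(=O)CCc2ccc3c(c2)CCC(C)(C)O3)c(O)c1
F2 | step 7 | 3-(2,2-dimethylchroman-6-yl)-1-[2,4,6-trihydroxy-3-(3-methylbuta-1,2-dien-1-yl)phenyl]propan-1-one | CC(C)=C=Cc1c(O)cc(O)c(C(=O)CCc2ccc3c(c2)CCC(C)(C)O3)c1O
F3 | step 5 | methyl 2-methylbut-3-en-2-yl carbonate | C=CC(C)(C)OC(=O)OC
F4 | step 4 | 2-[3-(2,2-dimethylchroman-6-yl)propanoyl]-4-iodobenzene-1,3,5-triyl triacetate | CC(=O)Oc1cc(OC(C)=O)c(I)c(OC(C)=O)c1C(=O)CCc1ccc2c(c1)CCC(C)(C)O2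
F5 | step 4 | 2-[3-(2,2-dimethylchroman-6-yl)propanoyl]-4-vinylbenzene-1,3,5-triyl triacetate | CC(=O)Oc1cc(OC(C)=O)c(C=C)c(OC(C)=O)c1C(=O)CCc1ccc2c(c1)CCC(C)(C)O2
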